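## Structural features

The target is a sesquineolignan. A 1-aryl-2,3-dimethyltetralin (ring A: the fused arene with C6–OMe and C7–OH; ring B: the saturated ring C1–C4; ring C: the guaiacyl ring on C1) carries on O4' of ring C a 1-(4-hydroxy-3-methoxyphenyl)propan-1-ol chain (ring D, carbinol C7'', methine C8''), joined through the C8''–O4' ether. Ring B holds three contiguous stereocentres, C1 (S, a diarylmethine), C2 (S) and C3 (R), with aryl, methyl and methyl all equatorial (1,2-trans, 2,3-trans, so 1,3-cis). The chain holds two more adjacent ones, C7'' (S) and C8'' (R), in the erythro relationship. Ring C insulates the two clusters from each other, so the chain must be set from the chiral pool and by reagent control, not by relay from the tetralin. Fragile points are the electron-rich phenol rings (oxidation), the para-oxygenated benzylic alcohol at C7'' (ionization in acid, hydrogenolysis), C8'' whenever C7'' is a carbonyl (enolization), and the doubly benzylic C1–H. The real difficulty is threefold: ring B has no heteroatom handle yet needs absolute and relative control at a diarylmethine; the ring A phenol must be told apart from the ring C phenol so that only O4' is alkylated; and the chain must be erythro and of one hand. The feature exploited is that C1 is bonded to C1' of ring C, para to O4'. With O4'–H free, C1 and ring C can be written as a para-quinone methide with C1 as the electrophilic exocyclic carbon, and the C2 methyl can be carried as a formyl group, which makes C2 an enamine carbon; joining C2 to C1 closes ring B. The same free O4'–H is afterwards the only site for the chain, because O7 of ring A stays benzylated.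

## Logic of the disconnections

33 to 32: the two O–CH2Ph bonds (O7 of ring A, O4 of ring D) are cut last. Both phenols must stay masked while organometallics and hydrides are used, and benzyl leaves under neutral hydrogen. The gain is a late stage without free phenols. The demand is that hydrogenolysis spares the C7''–OH and C8''–O bonds.

32 to 31: C7''–H is cut (carbinol back to ketone). A ketone next to the C8'' aryloxy centre allows a metal chelate to fix the face of hydride attack. The gain is that C7'' is no longer stereogenic and the bond to ring D becomes an acylation. The demand is chelation control (erythro) without enolization at C8''.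

31 to 27 and 29 (through 30): the C7''–C1 (ring D) bond is cut. An N-methoxy-N-methyl amide stops the aryl addition at the ketone. The gain is that ring D is a simple aryl bromide, one step from 28. The demand is that addition outruns α-deprotonation at C8''.

27 to 24 and 26: the O4'–C8'' bond is cut. Lactic acid supplies C8'' from the chiral pool, and 24 has one hydroxyl only, so the site is unambiguous. The gain is separation of tetralin and chain; 26 is one step from 25. The demand is clean SN2 inversion at a secondary α-carbonyl carbon.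

24 to 23, 22 and 21: the C2 methyl is traced back through CH2I and CH2OH to CHO, the carbon left by the ring closure. Because the ring C phenol is free, a sulfonate cannot be made selectively on 22; an iodide made under phosphonium activation is chosen, which only the aliphatic alcohol can enter. The demand is hydride displacement at a β-branched primary carbon.

21 to 19 (through 20): the C1–C2 bond is cut. C1 becomes the exocyclic carbon of the ring C quinone methide, C2 the α-carbon of an aldehyde. The gain is large: ring B and two stereocentres disappear, leaving an open chain with one stereocentre (C3). The demand is that C3 controls C1 and C2 through a chair, and that closure beats intermolecular addition.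

19 to 18 and 16: the silyl group is put back on O4', and the aldehyde carbon is rejoined to a terminal CH2 as an alkene. An acetal would need acid for removal, which the doubly para-oxygenated diaryl carbinol would not survive. A terminal alkene is inert to the aryllithium step and is opened under near-neutral oxidative conditions. The demand is an oxidative cleavage that spares arenes and carbinol, and a desilylation that does not start the ring closure early.

16 to 12 and 14 (through 15): the C1–C8a bond is cut. Bromine marks C8a on ring A, and the carbinol configuration is irrelevant because C1 becomes trigonal. The gain is two simple arenes, 14 being one step from 13. The demand is bromine–lithium exchange faster than any reaction at the alkene or the benzyl ether.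

12 to 11, 10 and 9: the C3 methyl is traced back through CH2OTs and CH2OH to the auxiliary carbonyl. Using that carbonyl as the future methyl, with the allyl arm as the future C2 and aldehyde carbon, avoids a separate homologation and aldehyde protection. The demand is that the hydride steps spare the aryl bromide and alkene.

9 to 7 and 4 (through 8): the C3–C4 bond is cut. A benzylic bromide and a chelated Z-enolate are the classical pair. The demand is high facial selectivity. The (4R)-auxiliary is required: the carbonyl carbon ends as methyl, which reverses the usual priority order.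

7 to 5 and 6; 4 to 3, 2 and 1: the N-acyl bond, the benzylic C–Br and C–O bonds and the aryl C–Br bond are cut. The demand is bromination para to the methoxy group of 1, which is the carbon that becomes C8a.

## Other disconnections considered

Alternative 1: The cut is at C1–C1' and C2–CH3 at once, with ring B left open.
- **Forward key step:** the (Z)-alkenyl pinacol boronate A2 is turned by MeLi into its methyl boronate complex. Pd(OAc)2 with the diphosphine MandyPhos and the ring C aryl triflate A3 should then induce a 1,2-metallate shift: methyl migrates from boron to C2 and the aryl group is delivered to C1, anti across the alkene, giving the secondary boronate A1 with C1 and C2 as in the target.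
- **In favour:** C1 and C2 are set together by a chiral catalyst and not by relay from C3. No stoichiometric auxiliary is needed, the union of the ring A and ring C pieces is convergent, and the C–B bond of A1 is a stereospecific handle for growing C3.
- **Against:** methyl is a small and reluctant migrating group. A β-aryl alkenyl pinacol boronate tends to transmetallate and give plain Suzuki coupling. The Z-alkenyl boronate must be made and kept geometrically pure. A1 still lacks C3, its methyl, C4 and the C4–C4a bond, so a boronate homologation setting the third stereocentre, a chain extension and an sp3–sp2 closure onto a hindered electron-rich aryl chloride would all have to follow.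
- **Comparison:** in absolute control of the diarylmethine the alternative is the better plan. In differentiating the ring A and ring C oxygens (silyl against benzyl) the two are equal. In ring construction the chosen plan is ahead, since step 13 makes ring B and two stereocentres in one operation, and the steps after A1 would probably outnumber those the chosen route spends on ring B.

Alternative 2: Ring B is cut at C1–C2 and C3–C4, the retron of a [4+2] cycloaddition.
- **Forward key step:** UV irradiation of the 2-benzylbenzaldehyde A5 should give, by 1,5-hydrogen shift from the diarylmethane CH2, the hydroxy-ortho-quinodimethane. Methyl (E)-crotonate A6 traps it to give tetralin A4, with the ring C aryl on C1, methyl on C2, the ester on C3 and a hydroxyl on C4.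
- **In favour:** two C–C bonds and the whole skeleton of rings A to C arise in one reagent-free step from an easily made diarylmethane. The E-geometry of A6 translates into the 2,3-trans relationship, and the C2 methyl is in place at once.
- **Against:** the cycloaddition is racemic unless a chiral Lewis acid can organize a simple monodentate crotonate, a weak point for a single-enantiomer target. β-Substituted acrylates are sluggish partners for short-lived photoenols, so reketonization may win. The configuration at C1 depends on the dienol geometry. A4 carries two functions the target lacks, so a benzylic deoxygenation at C4 and a three-step ester-to-methyl reduction at C3 must follow, in the presence of an allyl ether.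
- **Comparison:** in convergence and bonds formed per step the alternative is the better. In differentiating the two phenols (allyl against benzyl) it is equal. In absolute stereocontrol and in redox economy after ring closure the chosen plan is better, since step 13 leaves one formyl group to reduce and takes its absolute sense from an auxiliary-derived centre.

Alternative 3: Ring B is cut at C2–C3 and C1–C8a, dividing the tetralin into two arylpropene units.
- **Forward key step:** a photo-oxidant under visible light removes one electron from the more electron-rich alkene, O-benzylisoeugenol A8. The alkene of isoeugenol pivalate A9 attacks the radical cation β to β (C2–C3). The benzylic cation at C1 is captured by ring A of the pivalate unit para to its methoxy group (C1–C8a), and back electron transfer with proton shift gives tetralin A7.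
- **In favour:** it is by far the shortest way to the skeleton. Both methyl groups are native, so no redox adjustment is needed. The all-trans isomer is the thermodynamically preferred one. A7 already carries different groups on O7 (pivalate) and O4' (benzyl), so hydrogenolysis would free exactly the phenol needed for the chain.
- **Against:** the crossed coupling competes with both homodimerizations and relies on a small difference in oxidation potential. Radical cations of this kind often stop at cyclobutanes. The acyloxy group makes ring A of A9 a poorer trap for the C1 cation. There is no dependable way to impose absolute configuration on a radical-cation cycloaddition, so a resolution would be needed.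
- **Comparison:** in step and redox economy the alternative is clearly the better, and in differentiating the phenols it is equal. In chemoselectivity and above all in absolute stereocontrol the chosen plan is safer, because each of its stereocentres traces to an auxiliary, the chiral pool or a chair-controlled relay.

Key step: step 13

Assumption: 1, 5, 6, 13, 25 and 28 are taken as catalogue chemicals; locants follow tetralin numbering (C1–C8a) for rings A and B, primes for ring C and double primes for the chain (C7'' carbinol, C8'' methine, ring D); the CIP analysis of the target gives 1S, 2S, 3R, 7''S, 8''R.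

## Route

Step 1
Reactants: 1 4-(benzyloxy)-3-methoxybenzaldehyde (O-benzylvanillin)
Product: 2 4-(benzyloxy)-2-bromo-5-methoxybenzaldehyde
Conditions: Br2, NaOAc, AcOH, rt
Reagents that add atoms: bromine, BrBr
Why: Electrophilic aromatic bromination; the open position para to OMe and ortho to CHO is the most activated one (as with veratraldehyde), so bromine marks the carbon that becomes C8a.

Step 2
Reactants: 2 4-(benzyloxy)-2-bromo-5-methoxybenzaldehyde
Product: 3 [4-(benzyloxy)-2-bromo-5-methoxyphenyl]methanol
Conditions: NaBH4, MeOH/THF, 0 °C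
Reagents that add atoms: none
Why: Chemoselective borohydride reduction of the aryl aldehyde; the aryl bromide and benzyl ether are inert.

Step 3
Reactants: 3 [4-(benzyloxy)-2-bromo-5-methoxyphenyl]methanol
Product: 4 1-(benzyloxy)-5-bromo-4-(bromomethyl)-2-methoxybenzene
Conditions: PBr3, CH2Cl2, 0 °C
Reagents that add atoms: phosphorus tribromide, BrP(Br)Br
Why: Conversion of an electron-rich benzylic alcohol into the bromide via its phosphite ester; run cold and briefly to spare the benzyl ether.

Step 4
Reactants: 5 (4R)-4-benzyl-1,3-oxazolidin-2-one; 6 pent-4-enoyl chloride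
Product: 7 (4R)-4-benzyl-3-(pent-4-enoyl)-1,3-oxazolidin-2-one
Conditions: Et3N, DMAP (10 mol %), CH2Cl2, 0 °C → rt
Reagents that add atoms: none
Why: DMAP-catalysed N-acylation of the oxazolidinone through the acylpyridinium ion; this attaches the chiral auxiliary.

Step 5
Reactants: 7 (4R)-4-benzyl-3-(pent-4-enoyl)-1,3-oxazolidin-2-one; 4 1-(benzyloxy)-5-bromo-4-(bromomethyl)-2-methoxybenzene
Product: 9 (4R)-4-benzyl-3-[(2S)-2-{[4-(benzyloxy)-2-bromo-5-methoxyphenyl]methyl}pent-4-enoyl]-1,3-oxazolidin-2-one, via sodium enolate 8 (not isolated)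
Conditions: NaN(SiMe3)2, THF, −78 °C; then 4, −78 → −20 °C
Reagents that add atoms: none
Why: Evans asymmetric alkylation; the chelated (Z)-enolate 8 is attacked by the benzylic bromide on the face opposite the C4 benzyl group. With the (4R)-auxiliary this should give the (2S) centre, which becomes C3 (R) of the target once the carbonyl is reduced to methyl.

Step 6
Reactants: 9 (4R)-4-benzyl-3-[(2S)-2-{[4-(benzyloxy)-2-bromo-5-methoxyphenyl]methyl}pent-4-enoyl]-1,3-oxazolidin-2-one
Product: 10 (2S)-2-{[4-(benzyloxy)-2-bromo-5-methoxyphenyl]methyl}pent-4-en-1-ol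
Conditions: LiBH4, H2O (1 equiv), Et2O, 0 °C
Reagents that add atoms: none
Why: Reductive removal of the auxiliary by hydride attack at the exocyclic carbonyl; the α-centre is not deprotonated and the oxazolidinone is recovered.

Step 7
Reactants: 10 (2S)-2-{[4-(benzyloxy)-2-bromo-5-methoxyphenyl]methyl}pent-4-en-1-ol
Product: 11 (2S)-2-{[4-(benzyloxy)-2-bromo-5-methoxyphenyl]methyl}pent-4-en-1-yl 4-methylbenzenesulfonate
Conditions: TsCl, Et3N, DMAP (cat.), CH2Cl2, 0 °C → rt
Reagents that add atoms: 4-toluenesulfonyl chloride, Cc1ccc(S(=O)(=O)Cl)cc1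
Why: Sulfonylation of the only hydroxyl group.

Step 8
Reactants: 11 (2S)-2-{[4-(benzyloxy)-2-bromo-5-methoxyphenyl]methyl}pent-4-en-1-yl 4-methylbenzenesulfonate
Product: 12 1-(benzyloxy)-5-bromo-2-methoxy-4-[(2S)-2-methylpent-4-en-1-yl]benzene
Conditions: LiEt3BH, THF, 0 °C → rt
Reagents that add atoms: none
Why: SN2 hydride displacement of a β-branched primary tosylate, for which LiEt3BH is the standard reagent; the aryl bromide and terminal alkene should survive. The former auxiliary carbonyl becomes the C3 methyl, and the allyl arm is the latent C2 and formyl carbon.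

Step 9
Reactants: 13 vanillin (4-hydroxy-3-methoxybenzaldehyde)
Product: 14 4-[(tert-butyldimethylsilyl)oxy]-3-methoxybenzaldehyde
Conditions: t-BuMe2SiCl, imidazole, CH2Cl2, rt
Reagents that add atoms: tert-butyldimethylsilyl chloride, CC(C)(C)[Si](C)(C)Cl
Why: Silylation of the phenol; the silyl ether tolerates an aryllithium at −78 °C and can later be removed by fluoride without acid.

Step 10
Reactants: 12 1-(benzyloxy)-5-bromo-2-methoxy-4-[(2S)-2-methylpent-4-en-1-yl]benzene; 14 4-[(tert-butyldimethylsilyl)oxy]-3-methoxybenzaldehyde
Product: 16 {4-(benzyloxy)-5-methoxy-2-[(2S)-2-methylpent-4-en-1-yl]phenyl}{4-[(tert-butyldimethylsilyl)oxy]-3-methoxyphenyl}methanol (both carbinol epimers), via aryllithium 15 (not isolated)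
Conditions: n-BuLi, THF, −78 °C; then 14, −78 → −40 °C; sat. aq. NH4Cl
Reagents that add atoms: none
Why: Bromine–lithium exchange at −78 °C is faster than benzylic deprotonation or carbolithiation of the remote alkene, and 1,2-addition to the aldehyde forms C1–C8a. The carbinol configuration is irrelevant because C1 becomes trigonal in step 13.

Step 11
Reactants: 16 {4-(benzyloxy)-5-methoxy-2-[(2S)-2-methylpent-4-en-1-yl]phenyl}{4-[(tert-butyldimethylsilyl)oxy]-3-methoxyphenyl}methanol
Product: 18 (3R)-4-[4-(benzyloxy)-2-{[4-(tert-butyldimethylsilyloxy)-3-methoxyphenyl](hydroxy)methyl}-5-methoxyphenyl]-3-methylbutanal, via diol 17 (not isolated)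
Conditions: OsO4 (2 mol %), NaIO4 (4 equiv), 2,6-lutidine, dioxane/H2O 3:1, rt
Reagents that add atoms: osmium tetroxide, O=[Os](=O)(=O)=O (transfers the oxygen atoms of 17, one of which stays in 18); sodium periodate, [Na+].[O-]I(=O)(=O)=O (re-oxidant and cleaving agent, the ultimate oxygen source)
Why: Lemieux–Johnson oxidation; osmylation of the monosubstituted alkene gives diol 17 and periodate cleaves it in the same flask. 2,6-Lutidine keeps the medium near neutral, so the acid-labile diaryl carbinol and the silyl ether should survive; the terminal CH2 leaves as formaldehyde.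

Step 12
Reactants: 18 (3R)-4-[4-(benzyloxy)-2-{[4-(tert-butyldimethylsilyloxy)-3-methoxyphenyl](hydroxy)methyl}-5-methoxyphenyl]-3-methylbutanal
Product: 19 (3R)-4-[4-(benzyloxy)-2-[hydroxy(4-hydroxy-3-methoxyphenyl)methyl]-5-methoxyphenyl]-3-methylbutanal (either carbinol epimer)
Conditions: Bu4NF, AcOH (1:1), THF, 0 °C
Reagents that add atoms: none
Why: Fluoride cleavage of the aryl silyl ether, buffered with AcOH so that neither the aldehyde (aldol) nor the carbinol (ionization) is disturbed; 19 is used at once.

Step 13
Reactants: 19 (3R)-4-[4-(benzyloxy)-2-[hydroxy(4-hydroxy-3-methoxyphenyl)methyl]-5-methoxyphenyl]-3-methylbutanal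
Product: 21 (1S,2S,3R)-7-(benzyloxy)-1-(4-hydroxy-3-methoxyphenyl)-6-methoxy-3-methyl-1,2,3,4-tetrahydronaphthalene-2-carbaldehyde, via quinone methide enamine 20 (not isolated)
Conditions: pyrrolidine (30 mol %), PhCO2H (30 mol %), CHCl3 (0.02 M), 40 °C; aq. NaHCO3
Reagents that add atoms: none
Why: The pyrrolidinium benzoate buffer should condense the amine with the aldehyde to the E-enamine and ionize the 4-hydroxybenzhydrol, which is doubly activated (para-OH of ring C, para-OMe of ring A), to the neutral para-quinone methide, so both carbinol epimers give 20. The enamine carbon C2 then adds to the exocyclic carbon C1 in an intramolecular 1,6-conjugate addition driven by re-aromatization of ring C, and hydrolysis of the iminium ion returns the amine. The closest known reaction types are the secondary-amine-catalysed 1,6-addition of aldehydes to para-quinone methides and the acid-promoted generation of such methides from 4-hydroxybenzyl alcohols. Ring B closes 6-exo-trig with respect to the C1=C1' bond (enolexo with respect to the enamine) through a half-chair whose remaining ring atoms are the arene carbons C4a and C8a. C3 is the only stereocentre present and should control both new ones: its methyl takes the pseudo-equatorial site, and the bulky cyclohexadienone on C1 then also goes pseudo-equatorial, which sets C1 cis to the C3 methyl. C2 is formed trans to both neighbours and, because it stays α to the iminium or aldehyde carbon, can be corrected to the all-equatorial isomer by enamine–iminium equilibration. The step needs C-attack over N- or O-attack (hetero-adducts of the methide are reversible), ring closure over intermolecular addition (six-membered ring, high dilution) and facial selectivity at C1 (the equatorial C3 methyl in the chair). Only ring C can form a quinone methide, since both oxygens of ring A are ethers.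

Step 14
Reactants: 21 (1S,2S,3R)-7-(benzyloxy)-1-(4-hydroxy-3-methoxyphenyl)-6-methoxy-3-methyl-1,2,3,4-tetrahydronaphthalene-2-carbaldehyde
Product: 22 4-[(1S,2S,3R)-7-(benzyloxy)-2-(hydroxymethyl)-6-methoxy-3-methyl-1,2,3,4-tetrahydronaphthalen-1-yl]-2-methoxyphenol
Conditions: NaBH4, MeOH, 0 °C
Reagents that add atoms: none
Why: Borohydride reduction of the aldehyde; done promptly it also freezes the configuration at C2.

Step 15
Reactants: 22 4-[(1S,2S,3R)-7-(benzyloxy)-2-(hydroxymethyl)-6-methoxy-3-methyl-1,2,3,4-tetrahydronaphthalen-1-yl]-2-methoxyphenol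
Product: 23 4-[(1S,2S,3R)-7-(benzyloxy)-2-(iodomethyl)-6-methoxy-3-methyl-1,2,3,4-tetrahydronaphthalen-1-yl]-2-methoxyphenol
Conditions: PPh3, I2, imidazole (premixed), CH2Cl2, 0 °C → rt
Reagents that add atoms: iodine, II
Why: Appel-type iodination; only the aliphatic alcohol gives an alkoxyphosphonium ion open to SN2 displacement, so the free ring C phenol needs no protection, which a sulfonylation would not allow. Premixing the reagents keeps free iodine away from the phenol ring.

Step 16
Reactants: 23 4-[(1S,2S,3R)-7-(benzyloxy)-2-(iodomethyl)-6-methoxy-3-methyl-1,2,3,4-tetrahydronaphthalen-1-yl]-2-methoxyphenol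
Product: 24 4-[(1S,2S,3R)-7-(benzyloxy)-6-methoxy-2,3-dimethyl-1,2,3,4-tetrahydronaphthalen-1-yl]-2-methoxyphenol
Conditions: LiEt3BH (3.5 equiv), THF, 0 °C → rt
Reagents that add atoms: none
Why: SN2 hydride displacement of the primary iodide (one equivalent of hydride is consumed by the phenol); no stereocentre is touched and the former formyl carbon becomes the C2 methyl.

Step 17
Reactants: 25 ethyl (S)-lactate
Product: 26 (2S)-2-hydroxy-N-methoxy-N-methylpropanamide
Conditions: MeNH(OMe)·HCl, i-PrMgCl, THF, −20 → 0 °C
Reagents that add atoms: N,O-dimethylhydroxylamine hydrochloride, CNOC.Cl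
Why: Aminolysis of the ester by the chloromagnesium amide of N,O-dimethylhydroxylamine at low temperature, with retention of the lactate stereocentre.

Step 18
Reactants: 24 4-[(1S,2S,3R)-7-(benzyloxy)-6-methoxy-2,3-dimethyl-1,2,3,4-tetrahydronaphthalen-1-yl]-2-methoxyphenol; 26 (2S)-2-hydroxy-N-methoxy-N-methylpropanamide
Product: 27 (2R)-2-{4-[(1S,2S,3R)-7-(benzyloxy)-6-methoxy-2,3-dimethyl-1,2,3,4-tetrahydronaphthalen-1-yl]-2-methoxyphenoxy}-N-methoxy-N-methylpropanamide
Conditions: PPh3, DIAD, toluene, 0 °C → rt
Reagents that add atoms: none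
Why: Mitsunobu etherification; the phenol, the only acidic OH, displaces the activated α-carbonyl secondary alcohol by SN2 with inversion, (S) to (R), which sets C8''.

Step 19
Reactants: 28 4-bromo-2-methoxyphenol
Product: 29 1-(benzyloxy)-4-bromo-2-methoxybenzene
Conditions: BnBr, K2CO3, DMF, rt
Reagents that add atoms: benzyl bromide, BrCc1ccccc1
Why: Williamson ether synthesis on the phenoxide.

Step 20
Reactants: 27 (2R)-2-{4-[(1S,2S,3R)-7-(benzyloxy)-6-methoxy-2,3-dimethyl-1,2,3,4-tetrahydronaphthalen-1-yl]-2-methoxyphenoxy}-N-methoxy-N-methylpropanamide; 29 1-(benzyloxy)-4-bromo-2-methoxybenzene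
Product: 31 (2R)-1-[4-(benzyloxy)-3-methoxyphenyl]-2-{4-[(1S,2S,3R)-7-(benzyloxy)-6-methoxy-2,3-dimethyl-1,2,3,4-tetrahydronaphthalen-1-yl]-2-methoxyphenoxy}propan-1-one, via arylmagnesium bromide 30 (not isolated)
Conditions: 29, Mg, THF, 40 °C; then 27, THF, −20 → 0 °C; cold aq. NH4Cl
Reagents that add atoms: none
Why: Weinreb ketone synthesis; the Grignard reagent 30 adds once to give a chelated tetrahedral magnesium intermediate that collapses to the ketone only on quench. Low temperature and a buffered quench should keep the α-aryloxy centre C8'' intact.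

Step 21
Reactants: 31 (2R)-1-[4-(benzyloxy)-3-methoxyphenyl]-2-{4-[(1S,2S,3R)-7-(benzyloxy)-6-methoxy-2,3-dimethyl-1,2,3,4-tetrahydronaphthalen-1-yl]-2-methoxyphenoxy}propan-1-one
Product: 32 (1S,2R)-1-[4-(benzyloxy)-3-methoxyphenyl]-2-{4-[(1S,2S,3R)-7-(benzyloxy)-6-methoxy-2,3-dimethyl-1,2,3,4-tetrahydronaphthalen-1-yl]-2-methoxyphenoxy}propan-1-ol
Conditions: Zn(BH4)2 (0.15 M in Et2O), Et2O/CH2Cl2, −30 → 0 °C
Reagents that add atoms: none
Why: Chelation-controlled reduction (Cram chelate model); zinc bridges the carbonyl oxygen and the C8'' ether oxygen, helped by the ortho methoxy group of ring C, and hydride enters from the side of the C8'' hydrogen. This should give the erythro (1S,2R) alcohol and so sets C7''.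

Step 22
Reactants: 32 (1S,2R)-1-[4-(benzyloxy)-3-methoxyphenyl]-2-{4-[(1S,2S,3R)-7-(benzyloxy)-6-methoxy-2,3-dimethyl-1,2,3,4-tetrahydronaphthalen-1-yl]-2-methoxyphenoxy}propan-1-ol
Product: 33 4-[(1S,2R)-1-hydroxy-2-{4-[(1S,2S,3R)-7-hydroxy-6-methoxy-2,3-dimethyl-1,2,3,4-tetrahydronaphthalen-1-yl]-2-methoxyphenoxy}propyl]-2-methoxyphenol (CID53359464)
Conditions: H2 (1 atm), Pd/C (10 wt % Pd), EtOAc/EtOH, rt
Reagents that add atoms: none
Why: Hydrogenolysis of the two aryl benzyl ethers under neutral conditions; aryl O–benzyl bonds should be cleaved faster than the secondary benzylic C–OH or the alkyl aryl ether when no acid is present and the reaction is stopped at full conversion.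

## Compound list

1 | 4-(benzyloxy)-3-methoxybenzaldehyde | COc1cc(C=O)ccc1OCc1ccccc1 | starting material
2 | 4-(benzyloxy)-2-bromo-5-methoxybenzaldehyde | COc1cc(C=O)c(Br)cc1OCc1ccccc1 | intermediate
3 | [4-(benzyloxy)-2-bromo-5-methoxyphenyl]methanol | COc1cc(CO)c(Br)cc1OCc1ccccc1 | intermediate
4 | 1-(benzyloxy)-5-bromo-4-(bromomethyl)-2-methoxybenzene | COc1cc(CBr)c(Br)cc1OCc1ccccc1 | intermediate
5 | (4R)-4-benzyl-1,3-oxazolidin-2-one | O=C1N[C@H](Cc2ccccc2)CO1 | starting material
6 | pent-4-enoyl chloride | C=CCCC(=O)Cl | starting material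
7 | (4R)-4-benzyl-3-(pent-4-enoyl)-1,3-oxazolidin-2-one | C=CCCC(=O)N1[C@H](Cc2ccccc2)COC1=O | intermediate
8 | sodium (Z)-enolate of 7 | C=CC/C=C(\[O-])N1[C@H](Cc2ccccc2)COC1=O.[Na+] | intermediate (not isolated)
9 | (4R)-4-benzyl-3-[(2S)-2-{[4-(benzyloxy)-2-bromo-5-methoxyphenyl]methyl}pent-4-enoyl]-1,3-oxazolidin-2-one | COc1cc(C[C@@H](C(=O)N2[C@H](Cc3ccccc3)COC2=O)CC=C)c(Br)cc1OCc1ccccc1 | intermediate
10 | (2S)-2-{[4-(benzyloxy)-2-bromo-5-methoxyphenyl]methyl}pent-4-en-1-ol | COc1cc(C[C@@H](CO)CC=C)c(Br)cc1OCc1ccccc1 | intermediate
11 | (2S)-2-{[4-(benzyloxy)-2-bromo-5-methoxyphenyl]methyl}pent-4-en-1-yl 4-methylbenzenesulfonate | COc1cc(C[C@@H](COS(=O)(=O)c2ccc(C)cc2)CC=C)c(Br)cc1OCc1ccccc1 | intermediate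
12 | 1-(benzyloxy)-5-bromo-2-methoxy-4-[(2S)-2-methylpent-4-en-1-yl]benzene | COc1cc(C[C@@H](C)CC=C)c(Br)cc1OCc1ccccc1 | intermediate
13 | vanillin | COc1cc(C=O)ccc1O | starting material
14 | 4-[(tert-butyldimethylsilyl)oxy]-3-methoxybenzaldehyde | COc1cc(C=O)ccc1O[Si](C)(C)C(C)(C)C | intermediate
15 | {4-(benzyloxy)-5-methoxy-2-[(2S)-2-methylpent-4-en-1-yl]phenyl}lithium | [Li]c1cc(OCc2ccccc2)c(OC)cc1C[C@@H](C)CC=C | intermediate (not isolated)
16 | {4-(benzyloxy)-5-methoxy-2-[(2S)-2-methylpent-4-en-1-yl]phenyl}{4-[(tert-butyldimethylsilyl)oxy]-3-methoxyphenyl}methanol, both carbinol epimers | COc1cc(C(O)c2cc(OCc3ccccc3)c(OC)cc2C[C@@H](C)CC=C)ccc1O[Si](C)(C)C(C)(C)C | intermediate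
17 | (4R)-5-[4-(benzyloxy)-2-{[4-(tert-butyldimethylsilyloxy)-3-methoxyphenyl](hydroxy)methyl}-5-methoxyphenyl]-4-methylpentane-1,2-diol, epimers at C2 and at the carbinol | COc1cc(C(O)c2cc(OCc3ccccc3)c(OC)cc2C[C@@H](C)CC(O)CO)ccc1O[Si](C)(C)C(C)(C)C | intermediate (not isolated)
18 | (3R)-4-[4-(benzyloxy)-2-{[4-(tert-butyldimethylsilyloxy)-3-methoxyphenyl](hydroxy)methyl}-5-methoxyphenyl]-3-methylbutanal | COc1cc(C(O)c2cc(OCc3ccccc3)c(OC)cc2C[C@@H](C)CC=O)ccc1O[Si](C)(C)C(C)(C)C | intermediate
19 | (3R)-4-[4-(benzyloxy)-2-[hydroxy(4-hydroxy-3-methoxyphenyl)methyl]-5-methoxyphenyl]-3-methylbutanal | COc1cc(C(O)c2cc(OCc3ccccc3)c(OC)cc2C[C@@H](C)CC=O)ccc1O | intermediate (precursor of the key step)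
20 | 4-{[4-(benzyloxy)-5-methoxy-2-[(2R,3E)-2-methyl-4-(pyrrolidin-1-yl)but-3-en-1-yl]phenyl]methylidene}-2-methoxycyclohexa-2,5-dien-1-one | COC1=CC(=Cc2cc(OCc3ccccc3)c(OC)cc2C[C@@H](C)/C=C/N2CCCC2)C=CC1=O | intermediate (not isolated)
21 | (1S,2S,3R)-7-(benzyloxy)-1-(4-hydroxy-3-methoxyphenyl)-6-methoxy-3-methyl-1,2,3,4-tetrahydronaphthalene-2-carbaldehyde | COc1cc([C@H]2c3cc(OCc4ccccc4)c(OC)cc3C[C@@H](C)[C@@H]2C=O)ccc1O | intermediate (product of the key step)
22 | 4-[(1S,2S,3R)-7-(benzyloxy)-2-(hydroxymethyl)-6-methoxy-3-methyl-1,2,3,4-tetrahydronaphthalen-1-yl]-2-methoxyphenol | COc1cc([C@H]2c3cc(OCc4ccccc4)c(OC)cc3C[C@@H](C)[C@@H]2CO)ccc1O | intermediate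
23 | 4-[(1S,2S,3R)-7-(benzyloxy)-2-(iodomethyl)-6-methoxy-3-methyl-1,2,3,4-tetrahydronaphthalen-1-yl]-2-methoxyphenol | COc1cc([C@H]2c3cc(OCc4ccccc4)c(OC)cc3C[C@@H](C)[C@@H]2CI)ccc1O | intermediate
24 | 4-[(1S,2S,3R)-7-(benzyloxy)-6-methoxy-2,3-dimethyl-1,2,3,4-tetrahydronaphthalen-1-yl]-2-methoxyphenol | COc1cc([C@H]2c3cc(OCc4ccccc4)c(OC)cc3C[C@@H](C)[C@@H]2C)ccc1O | intermediate
25 | ethyl (S)-lactate | CCOC(=O)[C@H](C)O | starting material
26 | (2S)-2-hydroxy-N-methoxy-N-methylpropanamide | CON(C)C(=O)[C@H](C)O | intermediate
27 | (2R)-2-{4-[(1S,2S,3R)-7-(benzyloxy)-6-methoxy-2,3-dimethyl-1,2,3,4-tetrahydronaphthalen-1-yl]-2-methoxyphenoxy}-N-methoxy-N-methylpropanamide | CON(C)C(=O)[C@@H](C)Oc1ccc([C@H]2c3cc(OCc4ccccc4)c(OC)cc3C[C@@H](C)[C@@H]2C)cc1OC | intermediate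
28 | 4-bromo-2-methoxyphenol | COc1cc(Br)ccc1O | starting material
29 | 1-(benzyloxy)-4-bromo-2-methoxybenzene | COc1cc(Br)ccc1OCc1ccccc1 | intermediate
30 | [4-(benzyloxy)-3-methoxyphenyl]magnesium bromide | COc1cc([Mg]Br)ccc1OCc1ccccc1 | intermediate (not isolated)
31 | (2R)-1-[4-(benzyloxy)-3-methoxyphenyl]-2-{4-[(1S,2S,3R)-7-(benzyloxy)-6-methoxy-2,3-dimethyl-1,2,3,4-tetrahydronaphthalen-1-yl]-2-methoxyphenoxy}propan-1-one | COc1cc(C(=O)[C@@H](C)Oc2ccc([C@H]3c4cc(OCc5ccccc5)c(OC)cc4C[C@@H](C)[C@@H]3C)cc2OC)ccc1OCc1ccccc1 | intermediate
32 | (1S,2R)-1-[4-(benzyloxy)-3-methoxyphenyl]-2-{4-[(1S,2S,3R)-7-(benzyloxy)-6-methoxy-2,3-dimethyl-1,2,3,4-tetrahydronaphthalen-1-yl]-2-methoxyphenoxy}propan-1-ol | COc1cc([C@H](O)[C@@H](C)Oc2ccc([C@H]3c4cc(OCc5ccccc5)c(OC)cc4C[C@@H](C)[C@@H]3C)cc2OC)ccc1OCc1ccccc1 | intermediate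
33 | 4-[(1S,2R)-1-hydroxy-2-{4-[(1S,2S,3R)-7-hydroxy-6-methoxy-2,3-dimethyl-1,2,3,4-tetrahydronaphthalen-1-yl]-2-methoxyphenoxy}propyl]-2-methoxyphenol | COc1cc([C@H](O)[C@@H](C)Oc2ccc([C@H]3c4cc(O)c(OC)cc4C[C@@H](C)[C@@H]3C)cc2OC)ccc1O | target

## Step count and least certain steps

Total step count: 22. Longest linear sequence: 18 steps (steps 1, 2, 3, 5, 6, 7, 8, 10, 11, 12, 13, 14, 15, 16, 18, 20, 21, 22, from 1 to 33).

Step 13 (key step). Most likely to go wrong: insufficient facial selectivity at C1, because the chair preference is the only control element and C1 cannot be corrected afterwards; or oligomerization through intermolecular attack of the free phenol or the amine on the quinone methide. The fallback sets out from 18 and returns at 21, and uses a carbocation instead of a quinone methide and a preformed enol ether instead of an enamine. 18 is treated with Me3SiOTf and Et3N to give the bis(trimethylsilyl) compound F1 (enol silane and carbinol silyl ether). A catalytic Lewis acid (Sc(OTf)3 or BF3·OEt2, CH2Cl2, −78 °C) then ionizes the benzhydryl silyl ether to the doubly stabilized diarylcarbenium ion, which the enol silane captures in a Mukaiyama-type SN1 alkylation at low temperature. After brief DBU equilibration at C2 this gives the silyl-protected tetralin aldehyde F2, and Bu4NF/AcOH leads to 21. No free phenol is present during ring closure in this variant.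

Step 11. Most likely to go wrong: ionization or oxidation of the free, very electron-rich diaryl carbinol in the aqueous oxidizing medium, or over-oxidation next to the new aldehyde. The fallback sets out from 16 and returns at 19. The carbinol is first capped with Et3SiCl and imidazole to give the triethylsilyl ether F3. The alkene is then cleaved by ozonolysis with reductive work-up (O3, CH2Cl2/MeOH, −78 °C; PPh3) to give the doubly silylated aldehyde F4, and Bu4NF/AcOH removes both silyl groups to give 19.

Step 18. Most likely to go wrong: slow activation of the hindered α-hydroxy amide, so that the betaine is consumed by side reactions, or partial loss of stereospecificity. The fallback sets out from 24 and 25 and returns at 27, and uses sulfonate displacement instead of redox condensation. 25 is converted with Tf2O and 2,6-lutidine into ethyl (2S)-2-(trifluoromethylsulfonyloxy)propanoate F5. The phenoxide of 24 (K2CO3, MeCN, 0 °C) displaces the triflate with inversion to give the ethyl ester F6, and aminolysis with MeNH(OMe)·HCl and i-PrMgCl gives 27.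

Step 20. Most likely to go wrong: epimerization at C8'' by deprotonation of the amide by the basic Grignard reagent, or by enolization of the α-aryloxy ketone during work-up. The fallback sets out from 27 and returns at 32, and avoids the ketone. 27 is reduced with i-Bu2AlH at −78 °C to the aldehyde F7. 30 is transmetallated with ClTi(OiPr)3 to the non-chelating aryltitanium reagent F8, and its addition to F7 at −78 °C under Felkin–Anh control (aryloxy group anti to the incoming aryl) should give the erythro alcohol 32 directly.

Step 21. Most likely to go wrong: incomplete chelation, so that open-chain (Felkin–Anh) attack competes and lowers the erythro selectivity. The fallback sets out from 31 and returns at 32, and corrects the wrong isomer instead of avoiding it. The threo alcohol F9 is separated and inverted at C7'' by a Mitsunobu reaction with 4-nitrobenzoic acid to give the erythro 4-nitrobenzoate F10, and methanolysis (K2CO3, MeOH) gives 32.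

Step 22. Most likely to go wrong: over-reduction, that is hydrogenolysis of the para-oxygenated benzylic C7''–OH bond once the benzyl ethers are gone. The fallback sets out from 32 and returns at 33. The carbinol is silylated (t-BuMe2SiOTf, 2,6-lutidine) to the silyl ether F11, whose benzylic C–O bond should resist hydrogenolysis. The benzyl ethers are then removed (H2, Pd/C) to give the bis-phenol F12, and Bu4NF/AcOH releases 33.

Further compounds

F1 | step 13 | tert-butyl{4-[[4-(benzyloxy)-5-methoxy-2-[(2R)-2-methyl-4-(trimethylsilyloxy)but-3-en-1-yl]phenyl](trimethylsilyloxy)methyl]-2-methoxyphenoxy}dimethylsilane | COc1cc(C(O[Si](C)(C)C)c2cc(OCc3ccccc3)c(OC)cc2C[C@@H](C)C=CO[Si](C)(C)C)ccc1O[Si](C)(C)C(C)(C)C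
F2 | step 13 | (1S,2S,3R)-7-(benzyloxy)-1-{4-[(tert-butyldimethylsilyl)oxy]-3-methoxyphenyl}-6-methoxy-3-methyl-1,2,3,4-tetrahydronaphthalene-2-carbaldehyde | COc1cc([C@H]2c3cc(OCc4ccccc4)c(OC)cc3C[C@@H](C)[C@@H]2C=O)ccc1O[Si](C)(C)C(C)(C)C
F3 | step 11 | triethylsilyl ether of 16 at the carbinol oxygen | COc1cc(C(O[Si](CC)(CC)CC)c2cc(OCc3ccccc3)c(OC)cc2C[C@@H](C)CC=C)ccc1O[Si](C)(C)C(C)(C)C
F4 | step 11 | (3R)-4-[4-(benzyloxy)-2-{[4-(tert-butyldimethylsilyloxy)-3-methoxyphenyl](triethylsilyloxy)methyl}-5-methoxyphenyl]-3-methylbutanal | COc1cc(C(O[Si](CC)(CC)CC)c2cc(OCc3ccccc3)c(OC)cc2C[C@@H](C)CC=O)ccc1O[Si](C)(C)C(C)(C)C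
F5 | step 18 | ethyl (2S)-2-(trifluoromethylsulfonyloxy)propanoate | CCOC(=O)[C@H](C)OS(=O)(=O)C(F)(F)F
F6 | step 18 | ethyl (2R)-2-{4-[(1S,2S,3R)-7-(benzyloxy)-6-methoxy-2,3-dimethyl-1,2,3,4-tetrahydronaphthalen-1-yl]-2-methoxyphenoxy}propanoate | CCOC(=O)[C@@H](C)Oc1ccc([C@H]2c3cc(OCc4ccccc4)c(OC)cc3C[C@@H](C)[C@@H]2C)cc1OC
F7 | step 20 | (2R)-2-{4-[(1S,2S,3R)-7-(benzyloxy)-6-methoxy-2,3-dimethyl-1,2,3,4-tetrahydronaphthalen-1-yl]-2-methoxyphenoxy}propanal | O=C[C@@H](C)Oc1ccc([C@H]2c3cc(OCc4ccccc4)c(OC)cc3C[C@@H](C)[C@@H]2C)cc1OC
F8 | step 20 | [4-(benzyloxy)-3-methoxyphenyl]titanium triisopropoxide | COc1cc([Ti](OC(C)C)(OC(C)C)OC(C)C)ccc1OCc1ccccc1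
F9 | step 21 | (1R,2R)-1-[4-(benzyloxy)-3-methoxyphenyl]-2-{4-[(1S,2S,3R)-7-(benzyloxy)-6-methoxy-2,3-dimethyl-1,2,3,4-tetrahydronaphthalen-1-yl]-2-methoxyphenoxy}propan-1-ol (threo) | COc1cc([C@@H](O)[C@@H](C)Oc2ccc([C@H]3c4cc(OCc5ccccc5)c(OC)cc4C[C@@H](C)[C@@H]3C)cc2OC)ccc1OCc1ccccc1
F10 | step 21 | (1S,2R)-1-[4-(benzyloxy)-3-methoxyphenyl]-2-{4-[(1S,2S,3R)-7-(benzyloxy)-6-methoxy-2,3-dimethyl-1,2,3,4-tetrahydronaphthalen-1-yl]-2-methoxyphenoxy}propyl 4-nitrobenzoate | COc1cc([C@H](OC(=O)c2ccc([N+](=O)[O-])cc2)[C@@H](C)Oc2ccc([C@H]3c4cc(OCc5ccccc5)c(OC)cc4C[C@@H](C)[C@@H]3C)cc2OC)ccc1OCc1ccccc1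
F11 | step 22 | tert-butyldimethylsilyl ether of 32 at the C7'' oxygen | COc1cc([C@H](O[Si](C)(C)C(C)(C)C)[C@@H](C)Oc2ccc([C@H]3c4cc(OCc5ccccc5)c(OC)cc4C[C@@H](C)[C@@H]3C)cc2OC)ccc1OCc1ccccc1
F12 | step 22 | tert-butyldimethylsilyl ether of 33 at the C7'' oxygen | COc1cc([C@H](O[Si](C)(C)C(C)(C)C)[C@@H](C)Oc2ccc([C@H]3c4cc(O)c(OC)cc4C[C@@H](C)[C@@H]3C)cc2OC)ccc1O
A1 | alternative 1 | 2-[1-(4-benzyloxy-3-methoxyphenyl)-1-(2-chloro-4-methoxy-5-triisopropylsilyloxyphenyl)propan-2-yl]-4,4,5,5-tetramethyl-1,3,2-dioxaborolane (C1 and C2 as in the target) | COc1cc([C@H]([C@@H](C)B2OC(C)(C)C(C)(C)O2)c2cc(O[Si](C(C)C)(C(C)C)C(C)C)c(OC)cc2Cl)ccc1OCc1ccccc1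
A2 | alternative 1 | 2-[(Z)-2-(2-chloro-4-methoxy-5-triisopropylsilyloxyphenyl)ethenyl]-4,4,5,5-tetramethyl-1,3,2-dioxaborolane | COc1cc(Cl)c(/C=C\B2OC(C)(C)C(C)(C)O2)cc1O[Si](C(C)C)(C(C)C)C(C)C
A3 | alternative 1 | 4-(benzyloxy)-3-methoxyphenyl trifluoromethanesulfonate | COc1cc(OS(=O)(=O)C(F)(F)F)ccc1OCc1ccccc1
A4 | alternative 2 | methyl 1-(4-allyloxy-3-methoxyphenyl)-7-benzyloxy-4-hydroxy-6-methoxy-2-methyl-1,2,3,4-tetrahydronaphthalene-3-carboxylate (target numbering; C1, C2, C3 all-trans, 4-OH cis to the ester) | COc1cc([C@H]2c3cc(OCc4ccccc4)c(OC)cc3[C@@H](O)[C@@H](C(=O)OC)[C@@H]2C)ccc1OCC=C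
A5 | alternative 2 | 2-[(4-allyloxy-3-methoxyphenyl)methyl]-4-(benzyloxy)-5-methoxybenzaldehyde | COc1cc(C=O)c(Cc2ccc(OCC=C)c(OC)c2)cc1OCc1ccccc1
A6 | alternative 2 | methyl (E)-but-2-enoate | C/C=C/C(=O)OC
A7 | alternative 3 | (1S,2S,3R)-1-(4-benzyloxy-3-methoxyphenyl)-6-methoxy-2,3-dimethyl-1,2,3,4-tetrahydronaphthalen-7-yl 2,2-dimethylpropanoate (target numbering) | COc1cc([C@H]2c3cc(OC(=O)C(C)(C)C)c(OC)cc3C[C@@H](C)[C@@H]2C)ccc1OCc1ccccc1
A8 | alternative 3 | 1-(benzyloxy)-2-methoxy-4-[(E)-prop-1-en-1-yl]benzene | C/C=C/c1ccc(OCc2ccccc2)c(OC)c1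
A9 | alternative 3 | 2-methoxy-4-[(E)-prop-1-en-1-yl]phenyl 2,2-dimethylpropanoate | C/C=C/c1ccc(OC(=O)C(C)(C)C)c(OC)c1
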